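I began with the 3.00 mM of buffer acid set against the 10.5 mM of solid nucleophile in this flask.

electrophile 10 mM; buffer base 2.00 mM; buffer acid 3.00 mM; solid nucleophile 10.5 mM; protic impurity 0.200 mM; time 25 h

    electrophile + nucleophile → acid + product + leaving group (k1 = 12.7 /M/h)
    buffer acid ⇌ buffer base + acid, settled at all times (K2 = 2.0 × 10⁻⁸ M)
    protonated nucleophile ⇌ nucleophile + acid, settled at all times (K3 = 1.0 × 10⁻¹⁰ M)
    solid nucleophile ⇌ nucleophile, rate k4*(cs4 - [nucleophile]) while solid is left; crystals form when [nucleophile] > cs4 (cs4 = 4.9 mM, k4 = 0.193 /h)
    electrophile + protic impurity → quenched substrate (k5 = 2780 /M/h)

1. part of the electrophile that has reacted at 25 h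
2. pH of the solution at 25 h

- acid is the free proton; pH is minus the decimal logarithm of its molar concentration
- solid nucleophile is a solid; its amount is given per volume of the solution
- at the start none of the solid nucleophile is in solution
- run time (flask): 25 h

I turned the constants into times, taking the coupling with [nucleophile] at its solubility:

| Step | Time |
|---|---|
| half-life of protic impurity, electrophile as charged | 1.50 min |
| dissolving the charge at the fastest rate | 11.1 h |
| half-life of electrophile by coupling | 11.1 h |

The first row is far shorter than the run, so I let the protic impurity take 2.00% of the electrophile at once. The second row is also shorter than the run, so I counted the solid as dissolved by the asked time. The third row is shorter as well, so time alone did not hold the coupling back.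

The brake lay in the protons. The nucleophile is the stronger base, since the constant of its protonated form is smaller than that of the buffer acid. It therefore takes the protons of the buffer acid, and each coupling then costs two nucleophiles, one coupled and one protonated. That gave me the base budget, the product at which the uncoupled nucleophile just equals the protons from the charged buffer acid plus those released by coupling: half of what remains of the nucleophile after the buffer acid is paid, 3.75 mM. It is a limiting-reagent count with protons included, but I took it as an estimate for the run time and not as a ceiling, since buffer base can take up protons as well. I committed to 39.5% reacted and reckoned no pH.

The forecast gave 37% (33% to 41%) and pH 9 (8.8 to 9.3), on the grounds that “the acid released by the reaction pulls the free nucleophile down”. My figure lay above its centre.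

The flask gave 37.5% and pH 9.00, both inside the forecast's ranges. By 25.0 h the electrophile's half-life by coupling had reached 86 h, long against the run. The leaving group stood at 3.55 mM, just under the budget of 3.75 mM, and at 250 h it stood at 4.90 mM, past the budget.

In the neighbour flask charged with 6.3 mM of solid nucleophile, the budget is 1.65 mM, which gives 18.5% reacted. That flask gave 20.1%, below the forecast's low end.

The constants come from no measurement; the flask was simulated.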